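## Retrosynthetic overview
1. The butenolide is the only ring that is built (the furan is bought). It is closed last through its lactone O–C5 bond, by 5-exo-dig anti addition of a carboxylate to the alkyne of a (Z)-2-en-4-ynoic acid. This closure also fixes the Z-ylidene geometry.
2. That acid forms in the same flask from methacrylic acid (its β-C–H cis to CO2H) and the silver acetylide released from a silyl-capped alkyne.
3. The CH2–CH2 bond three carbons beyond the stereocentre comes from a copper-catalysed coupling of a chiral alkyl Grignard reagent with an (E)-allylic acetate.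
4. The stereocentre comes from a rhodium-catalysed asymmetric conjugate alkynylation of crotonaldehyde.
5. The diene–furan part comes from geranyl acetate: SeO2 allylic oxidation, then displacement of the acetate by furan-3-ylmethyl Grignard reagent.

Assumption: (R)-DTBM-SEGPHOS is taken to give the (S)-configured β-alkynyl aldehyde. If the sense of induction is opposite, the equally available (S)-ligand is used.

## Route

Step 1
Reactants: 1 furan-3-ylmethanol
Product: 2 3-(chloromethyl)furan
Conditions: SOCl2, pyridine, Et2O, 0 °C; used as an ethereal solution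
Reagents that add atoms: thionyl chloride, O=S(Cl)Cl
Why: Chlorodehydroxylation through the chlorosulfite (SN2) is fast on this primary furylmethyl alcohol, and pyridine keeps the acid-sensitive furan intact; no stereocentre is involved.

Step 2
Reactants: 3 geranyl acetate
Product: 4 (2E,6E)-8-hydroxy-3,7-dimethylocta-2,6-dien-1-yl acetate
Conditions: SeO2 (0.3 equiv), t-BuOOH (3 equiv), CH2Cl2, rt
Reagents that add atoms: tert-butyl hydroperoxide (terminal O source, relayed by SeO2), CC(C)(C)OO
Why: Catalytic SeO2 allylic oxidation (ene reaction, then [2,3]-sigmatropic shift) attacks the electron-richer distal trisubstituted alkene and hydroxylates its E-methyl group, while the alkene next to the acetate is deactivated.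

Step 3
Reactants: 2 3-(chloromethyl)furan; 4 (2E,6E)-8-hydroxy-3,7-dimethylocta-2,6-dien-1-yl acetate
Product: 7 (2E,6E)-9-(furan-3-yl)-2,6-dimethylnona-2,6-dien-1-yl acetate, via furan-3-ylmethylmagnesium chloride 5 (not isolated), via chloromagnesium alkoxide 6 (not isolated)
Conditions: Mg, THF, 0 °C (5, 2.5 equiv); 4, Li2CuCl4 (5 mol%), THF, −20 to 0 °C; then Ac2O, DMAP (cat.), 0 °C to rt
Reagents that add atoms: acetic anhydride, CC(=O)OC(C)=O
Why: In this copper-catalysed Grignard–allylic acetate coupling (Fouquet–Schlosser type) the first equivalent of 5 only deprotonates the OH, the second displaces the acetate at the α-carbon because the γ-carbon is fully substituted (E geometry kept), and alkoxide 6 is acetylated in the same flask.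

Step 4
Reactants: 8 (E)-crotonaldehyde; 9 (triisopropylsilyl)acetylene
Product: 11 (S)-3-methyl-5-(triisopropylsilyl)pent-4-yn-1-ol, via (S)-3-methyl-5-(triisopropylsilyl)pent-4-ynal 10 (not isolated)
Conditions: [Rh(OAc)(C2H4)2]2 (2.5 mol%), (R)-DTBM-SEGPHOS (5.5 mol%), MeOH, 40 °C; then NaBH4, 0 °C
Reagents that add atoms: none
Why: In this rhodium-catalysed asymmetric conjugate alkynylation the alkynylrhodium species held in the bulky bisphosphine pocket adds to one face of the enal and sets the (S)-methyl stereocentre, the bulky silyl group suppresses alkyne dimerisation, and borohydride reduction secures the aldehyde as the alcohol.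

Step 5
Reactants: 11 (S)-3-methyl-5-(triisopropylsilyl)pent-4-yn-1-ol
Product: 12 (S)-(5-bromo-3-methylpent-1-yn-1-yl)triisopropylsilane
Conditions: CBr4, PPh3, CH2Cl2, 0 °C
Reagents that add atoms: carbon tetrabromide, BrC(Br)(Br)Br
Why: The Appel reaction converts the primary alcohol to the bromide under neutral conditions, two carbons away from the stereocentre, which is untouched.

Step 6
Reactants: 12 (S)-(5-bromo-3-methylpent-1-yn-1-yl)triisopropylsilane; 7 (2E,6E)-9-(furan-3-yl)-2,6-dimethylnona-2,6-dien-1-yl acetate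
Product: 14 [(3S,7E,11E)-14-(furan-3-yl)-3,7,11-trimethyltetradeca-7,11-dien-1-yn-1-yl]triisopropylsilane, via alkylmagnesium bromide 13 (not isolated)
Conditions: Mg, THF, rt (13, 1.5 equiv); 7, Li2CuCl4 (5 mol%), THF, −20 to 0 °C, rapid addition
Reagents that add atoms: none
Why: In this copper-catalysed Grignard–allylic acetate coupling, low temperature, THF and rapid addition keep copper as the dialkylcuprate, which substitutes the unhindered primary α-carbon with retention of the E-alkene; the silyl cap protects the alkyne and the stereocentre is remote.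

Step 7
Reactants: 14 [(3S,7E,11E)-14-(furan-3-yl)-3,7,11-trimethyltetradeca-7,11-dien-1-yn-1-yl]triisopropylsilane; 15 methacrylic acid
Product: 18 (5Z)-5-[(2S,6E,10E)-13-(furan-3-yl)-2,6,10-trimethyltrideca-6,10-dien-1-ylidene]-3-methylfuran-2(5H)-one, via silver acetylide 16 (not isolated), via Z-enynoic acid 17 (not isolated)
Conditions: AgF (1.2 equiv), MeCN, rt, dark; then 15 (3 equiv), [Cp*RhCl2]2 (2.5 mol%), AgOAc (2 equiv), t-AmOH, 70 °C
Reagents that add atoms: none
Why: Proposed new method: a desilylative oxidative vinylic C–H alkynylation/lactonisation in which silver does three jobs. AgF removes the silyl group and holds the alkyne as acetylide 16, so no free alkyne remains to insert and give a 2-pyranone. Cp*Rh(OAc)2 formed in situ metalates the β-C–H of 15 that lies cis to the carboxylate (concerted metalation–deprotonation, five-membered rhodacycle). 16 passes its alkynyl group to trivalent rhodium, and C(sp2)–C(sp) reductive elimination can only give the Z-acid 17. Two monovalent silver ions return monovalent rhodium to the trivalent state. Silver-activated 17 then closes the O–C5 bond by 5-exo-dig anti addition and protodemetalation, which places O and the side chain cis (Z) and leaves the propargylic stereocentre alone because no strong base is present. The closest known reaction types are the rhodium/silver oxidative coupling of benzoic acids with terminal alkynes to 3-ylidenephthalides, the rhodium-catalysed annulation of acrylic acids with internal alkynes, and the silver-catalysed lactonisation of (Z)-2-en-4-ynoic acids.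

## Compound list
1 | furan-3-ylmethanol | OCc1ccoc1 | starting material
2 | 3-(chloromethyl)furan | ClCc1ccoc1 | intermediate
3 | geranyl acetate | CC(C)=CCC/C(C)=C/COC(C)=O | starting material
4 | (2E,6E)-8-hydroxy-3,7-dimethylocta-2,6-dien-1-yl acetate | OC/C(C)=C/CC/C(C)=C/COC(C)=O | intermediate
5 | furan-3-ylmethylmagnesium chloride | Cl[Mg]Cc1ccoc1 | intermediate
6 | chloromagnesium (2E,6E)-9-(furan-3-yl)-2,6-dimethylnona-2,6-dien-1-olate | Cl[Mg]OC/C(C)=C/CC/C(C)=C/CCc1ccoc1 | intermediate
7 | (2E,6E)-9-(furan-3-yl)-2,6-dimethylnona-2,6-dien-1-yl acetate | CC(=O)OC/C(C)=C/CC/C(C)=C/CCc1ccoc1 | intermediate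
8 | (E)-crotonaldehyde | C/C=C/C=O | starting material
9 | (triisopropylsilyl)acetylene | C#C[Si](C(C)C)(C(C)C)C(C)C | starting material
10 | (S)-3-methyl-5-(triisopropylsilyl)pent-4-ynal | CC(C)[Si](C#C[C@@H](C)CC=O)(C(C)C)C(C)C | intermediate
11 | (S)-3-methyl-5-(triisopropylsilyl)pent-4-yn-1-ol | CC(C)[Si](C#C[C@@H](C)CCO)(C(C)C)C(C)C | intermediate
12 | (S)-(5-bromo-3-methylpent-1-yn-1-yl)triisopropylsilane | CC(C)[Si](C#C[C@@H](C)CCBr)(C(C)C)C(C)C | intermediate
13 | [(S)-3-methyl-5-(triisopropylsilyl)pent-4-yn-1-yl]magnesium bromide | CC(C)[Si](C#C[C@@H](C)CC[Mg]Br)(C(C)C)C(C)C | intermediate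
14 | [(3S,7E,11E)-14-(furan-3-yl)-3,7,11-trimethyltetradeca-7,11-dien-1-yn-1-yl]triisopropylsilane | CC(C)[Si](C#C[C@@H](C)CCC/C(C)=C/CC/C(C)=C/CCc1ccoc1)(C(C)C)C(C)C | intermediate
15 | methacrylic acid | C=C(C)C(=O)O | starting material
16 | silver (3S,7E,11E)-14-(furan-3-yl)-3,7,11-trimethyltetradeca-7,11-dien-1-yn-1-ide | [Ag]C#C[C@@H](C)CCC/C(C)=C/CC/C(C)=C/CCc1ccoc1 | intermediate
17 | (2Z,6S,10E,14E)-17-(furan-3-yl)-2,6,10,14-tetramethylheptadeca-2,10,14-trien-4-ynoic acid | OC(=O)/C(C)=C\C#C[C@@H](C)CCC/C(C)=C/CC/C(C)=C/CCc1ccoc1 | intermediate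
18 | (5Z)-5-[(2S,6E,10E)-13-(furan-3-yl)-2,6,10-trimethyltrideca-6,10-dien-1-ylidene]-3-methylfuran-2(5H)-one | CC1=C/C(=C/[C@@H](C)CCC/C(C)=C/CC/C(C)=C/CCc2ccoc2)OC1=O | target

## Step count and risks
Total step count: 7.
Longest linear sequence: 4 steps. Two branches tie at this length: steps 2, 3, 6, 7 from 3, and steps 4, 5, 6, 7 from 8 and 9.

**Step 7 (the proposed new step).** Alkynyl transfer from 16 to the rhodacycle may be slow. Diyne formation, 6-endo closure to the 2-pyranone or metalation of the furan may compete.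

The fallback uses known chemistry. It sets out from 14 and comes back at 18. TBAF in THF frees the terminal alkyne 3-[(3E,7E,12S)-4,8,12-trimethyltetradeca-3,7-dien-13-yn-1-yl]furan F1. Separately, commercial propargyl alcohol is carbometalated (MeMgBr, CuI, Et2O, then I2) to (Z)-3-iodo-2-methylprop-2-en-1-ol F2. CrO3/H2SO4 in acetone oxidises this to (Z)-3-iodo-2-methylprop-2-enoic acid F3. F1 and F3 with Pd(PPh3)4, CuI and Et3N in MeCN undergo the established tandem Sonogashira coupling/5-exo-dig lactonisation through 17 to 18.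

**Step 4.** Crotonaldehyde is the smallest possible enal, so the ee may be lower than for larger enals, and the aldehyde may oligomerise.

The fallback replaces catalytic face selection by a stereospecific displacement. It sets out from 9 and comes back at 11.
- n-BuLi, then N-methoxy-N-methylacetamide, gives 4-(triisopropylsilyl)but-3-yn-2-one F4.
- Transfer hydrogenation with RuCl(p-cymene)[(S,S)-TsDPEN] in i-PrOH gives (S)-4-(triisopropylsilyl)but-3-yn-2-ol F5.
- MsCl/Et3N gives (S)-4-(triisopropylsilyl)but-3-yn-2-yl methanesulfonate F6.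
- Sodium dimethyl malonate displaces the mesylate by SN2 with inversion to dimethyl 2-[(S)-4-(triisopropylsilyl)but-3-yn-2-yl]propanedioate F7.
- Krapcho demethoxycarbonylation (LiCl, wet DMSO, 140 °C) gives methyl (S)-3-methyl-5-(triisopropylsilyl)pent-4-ynoate F8.
- LiAlH4 reduces F8 to 11.

**Step 6.** Attack at the γ-carbon (branched product with a 1,1-disubstituted alkene) or at the acetate carbonyl would waste the chiral Grignard reagent.

The fallback reverses the polarity (allyl sulfone anion plus alkyl bromide). It sets out from 7 and 12 and comes back at 14. NaSO2Ph with Pd(PPh3)4 in THF/MeOH converts 7 into 3-[(3E,7E)-9-(benzenesulfonyl)-4,8-dimethylnona-3,7-dien-1-yl]furan F9. n-BuLi in THF/DMPU at −78 °C, then 12, gives [(3S,7E,11E)-6-(benzenesulfonyl)-14-(furan-3-yl)-3,7,11-trimethyltetradeca-7,11-dien-1-yn-1-yl]triisopropylsilane F10 as a mixture of epimers at the sulfonyl carbon. PdCl2(dppp)/LiBHEt3 in THF at 0 °C removes the sulfonyl group without moving the alkene and gives 14.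

## Further compounds
F1 | step 7 | 3-[(3E,7E,12S)-4,8,12-trimethyltetradeca-3,7-dien-13-yn-1-yl]furan | C#C[C@@H](C)CCC/C(C)=C/CC/C(C)=C/CCc1ccoc1
F2 | step 7 | (Z)-3-iodo-2-methylprop-2-en-1-ol | OC/C(C)=C\I
F3 | step 7 | (Z)-3-iodo-2-methylprop-2-enoic acid | OC(=O)/C(C)=C\I
F4 | step 4 | 4-(triisopropylsilyl)but-3-yn-2-one | CC(=O)C#C[Si](C(C)C)(C(C)C)C(C)C
F5 | step 4 | (S)-4-(triisopropylsilyl)but-3-yn-2-ol | CC(C)[Si](C#C[C@H](C)O)(C(C)C)C(C)C
F6 | step 4 | (S)-4-(triisopropylsilyl)but-3-yn-2-yl methanesulfonate | CC(C)[Si](C#C[C@H](C)OS(C)(=O)=O)(C(C)C)C(C)C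
F7 | step 4 | dimethyl 2-[(S)-4-(triisopropylsilyl)but-3-yn-2-yl]propanedioate | CC(C)[Si](C#C[C@@H](C)C(C(=O)OC)C(=O)OC)(C(C)C)C(C)C
F8 | step 4 | methyl (S)-3-methyl-5-(triisopropylsilyl)pent-4-ynoate | CC(C)[Si](C#C[C@@H](C)CC(=O)OC)(C(C)C)C(C)C
F9 | step 6 | 3-[(3E,7E)-9-(benzenesulfonyl)-4,8-dimethylnona-3,7-dien-1-yl]furan | O=S(=O)(C/C(C)=C/CC/C(C)=C/CCc1ccoc1)c1ccccc1
F10 | step 6 | [(3S,7E,11E)-6-(benzenesulfonyl)-14-(furan-3-yl)-3,7,11-trimethyltetradeca-7,11-dien-1-yn-1-yl]triisopropylsilane | CC(C)[Si](C#C[C@@H](C)CCC(/C(C)=C/CC/C(C)=C/CCc1ccoc1)S(=O)(=O)c1ccccc1)(C(C)C)C(C)C
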